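The constants come from no measurement; what happens was integrated by code.

I expected a leftover of L when I handed this flask over.

L 0.050 M; Z 0.0450 M; Q 2.5 mM

    Z → E (k1 = 0.039 /min)
    Q → G (k2 = 1.1 /min)
    L + Z + Q → Q + J (k3 = 2300 /M²/min)

* apparent order in Z when 10% of the L are converted (percent change of the rate of making J for one percent more Z charged)

I worked with the fraction of L left, not the J made. I held cZ at its charge. L then fell pseudo-first-order, with a coefficient that decayed as cQ did. So ln(charged cL / cL) climbed to a ceiling:

k3·cZ·cQ/k2 = 0.235

I called this ceiling the reach of the catalyst, the logarithm of charged L over final L. It put the final L at:

exp(−reach) = 79.0%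

My note said L would stand near that figure after Q had decayed. It also said not to touch the charge of Z, since with cZ held the reach is proportional to it.

The mark used up part of the reach:

ln(charged cL / cL) at the mark = 0.105
share of the reach spent, s = 0.448
live Q at the mark = 55.2%

One percent more Z stretched the reach by one percent, so live Q gained s/(1−s) percent. Z itself added its charge over what stood at the mark, with step 3 counted and the loss to E ignored:

order = 0.812 + 1.13 = 1.94

The forecast said 2.2, higher than my figure, reasoning "more Z reaches the mark sooner with more live catalyst".

The simulation gave 2.2, which matched the forecast and stood above my reckoning.

In this flask each Q turned over at 5.2 /min with L and Z as charged, faster than the 1.1 /min at which it was lost, and after 5.00 min the flask held Q at 0.409% of its charge and L at 81.8% of its charge, against the 79.0% from the reach with cZ held. After 100 min L stood at 81.7%, with Z down to 1.60%.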